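**Retrosynthetic overview**
1. Dinorspiculoic acid A ⇐ its methyl ester, by O–CH3 cleavage as the last step.
2. Methyl ester ⇐ two acyclic halves joined in one flask: Stille coupling (C8–C9) of a C1–C8 keto vinylstannane with a C9–C12 phenyldienyl iodide gives a tetraenone that is not isolated and closes by intramolecular [4+2] cycloaddition. C3–C7 closes the cyclopentanone and C2–C10 the cyclohexene, so both rings form in the same event; no ring exists before it.
3. Keto stannane ⇐ C5–C6 bond by Marshall propargylation of an enoate aldehyde (sets C6, selects C4), then hydrostannation and oxidation; the aldehyde ⇐ cross-metathesis.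
4. Dienyl iodide ⇐ syn-ethylcupration/iodination of (E)-1-phenylbut-1-en-3-yne.

Assumption: the SMILES is read as (1R,3R,3aS,4S,5R,7aS) with an E styryl group. Open-chain locants are dodecatetraenoate numbers (C1 = ester carbon; ring-fusion carbons C3 and C7, ketone C5, quaternary carbons C2 and C10).

**Step 1**
Reactants: 1 rac-2-methylbut-3-en-1-ol; 2 methyl 2-ethylacrylate (methyl 2-methylidenebutanoate)
Product: 3 methyl (2E)-2-ethyl-5-hydroxy-4-methylpent-2-enoate (racemic at C4)
Conditions: 2 (5 equiv), RuCl2(=CH-C6H4-2-OiPr)(H2IMes) (second-generation Hoveyda–Grubbs catalyst, 5 mol %), CH2Cl2, 40 °C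
Reagents that add atoms: none
Why: Olefin cross-metathesis between a monosubstituted alkene and a 1,1-disubstituted acrylate favours the cross product and gives the trisubstituted enoate as the E isomer (ester trans to the chain) under reversible, thermodynamic conditions; C4 is already present and stays racemic.

**Step 2**
Reactants: 3 methyl (2E)-2-ethyl-5-hydroxy-4-methylpent-2-enoate
Product: 4 methyl (2E)-2-ethyl-4-methyl-5-oxopent-2-enoate (racemic)
Conditions: Dess–Martin periodinane, CH2Cl2, 0 → 25 °C; filtered and used at once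
Reagents that add atoms: none
Why: Dess–Martin oxidation stops at the aldehyde under neutral conditions and creates no stereocentre; the β,γ-unsaturated aldehyde is used cold and immediately so that it does not slip into conjugation.

**Step 3**
Reactants: 5 pent-3-yn-2-one
Product: 6 (S)-pent-3-yn-2-ol
Conditions: RuCl(p-cymene)[(S,S)-TsDPEN] (0.5 mol %), i-PrOH, 25 °C
Reagents that add atoms: none
Why: Noyori asymmetric transfer hydrogenation of an alkynyl ketone, in which the alkyne takes the place an aryl group would have, so the (S,S) catalyst delivers hydride to the face that gives the S alcohol (typically ≥97% ee).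

**Step 4**
Reactants: 6 (S)-pent-3-yn-2-ol
Product: 7 (S)-pent-3-yn-2-yl methanesulfonate
Conditions: MsCl, Et3N, CH2Cl2, −78 °C; used crude
Reagents that add atoms: methanesulfonyl chloride, CS(=O)(=O)Cl
Why: Mesylation forms the O–S bond only, so the C–O bond and the S configuration are untouched.

**Step 5**
Reactants: 4 methyl (2E)-2-ethyl-4-methyl-5-oxopent-2-enoate (2.5 equiv); 7 (S)-pent-3-yn-2-yl methanesulfonate
Product: 9 methyl (2E,4R,5S,6R)-2-ethyl-5-hydroxy-4,6-dimethylnon-2-en-7-ynoate, via allenylzinc 8 (not isolated)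
Conditions: Pd(OAc)2 (5 mol %), PPh3 (5 mol %), Et2Zn (3 equiv), THF, −78 → −20 °C; aq. NH4Cl; chromatography
Reagents that add atoms: none
Why: Marshall propargylation, in which zerovalent palladium displaces the mesylate in an anti SN2′ sense, Et2Zn transmetalates to allenylzinc 8 with retention and 8 adds through a cyclic SE2′ transition state, so C6 forms with net inversion of the mesylate carbon (S → 6R) and anti to the new C5 hydroxyl (5S); the reagent is Felkin-matched with the R enantiomer of racemic 4, which reacts preferentially when 4 is in excess to give the 4,5-syn-5,6-anti isomer, and the minor 4S diastereomer is removed by chromatography.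

**Step 6**
Reactants: 9 methyl (2E,4R,5S,6R)-2-ethyl-5-hydroxy-4,6-dimethylnon-2-en-7-ynoate
Product: 10 methyl (2E,4R,5S,6R,7E)-2-ethyl-5-hydroxy-4,6-dimethyl-8-(tributylstannyl)nona-2,7-dienoate
Conditions: Bu3SnH (1.3 equiv), PdCl2(PPh3)2 (3 mol %), THF, 0 °C
Reagents that add atoms: tributyltin hydride, CCCC[SnH](CCCC)CCCC
Why: Palladium-catalysed hydrostannation is a syn addition that places tin on the less hindered, methyl-bearing alkyne carbon and hydrogen next to the branched C6, giving the 7E vinylstannane without touching any sp3 centre.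

**Step 7**
Reactants: 10 methyl (2E,4R,5S,6R,7E)-2-ethyl-5-hydroxy-4,6-dimethyl-8-(tributylstannyl)nona-2,7-dienoate
Product: 11 methyl (2E,4R,6R,7E)-2-ethyl-4,6-dimethyl-5-oxo-8-(tributylstannyl)nona-2,7-dienoate
Conditions: Dess–Martin periodinane, pyridine, CH2Cl2, 0 °C; short pad of deactivated silica
Reagents that add atoms: none
Why: Buffered Dess–Martin oxidation gives the C5 ketone without protodestannylation, and C4 and C6 survive because allylic 1,3-strain holds their C–H bonds in the plane of the neighbouring alkenes, leaving them no more acidic than ordinary ketone α-methines.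

**Step 8**
Reactants: 12 (E)-(2-bromoethenyl)benzene
Product: 13 (E)-but-1-en-3-yn-1-ylbenzene
Conditions: HC≡CMgBr, ZnBr2, THF, 0 °C; then 12, Pd(PPh3)4 (3 mol %), 25 °C
Reagents that add atoms: ethynylmagnesium bromide, C#C[Mg]Br
Why: Negishi alkynylation, in which oxidative addition of zerovalent palladium into the vinyl C–Br bond and reductive elimination both proceed with retention, so the E alkene is kept.

**Step 9**
Reactants: 13 (E)-but-1-en-3-yn-1-ylbenzene
Product: 15 (1E,3E)-2-ethyl-1-iodo-4-phenylbuta-1,3-diene, via dienylcopper 14 (not isolated)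
Conditions: EtMgBr, CuBr·SMe2, Et2O/Me2S, −45 °C; then 13, −25 °C; then I2, −40 → 0 °C
Reagents that add atoms: ethylmagnesium bromide, CC[Mg]Br; iodine, II
Why: Normant carbocupration is a syn addition that delivers ethyl to the internal alkyne carbon and copper to the terminal one, and iodinolysis of the vinyl–copper bond goes with retention, so ethyl and iodine end up cis (1E).

**Step 10**
Reactants: 11 methyl (2E,4R,6R,7E)-2-ethyl-4,6-dimethyl-5-oxo-8-(tributylstannyl)nona-2,7-dienoate; 15 (1E,3E)-2-ethyl-1-iodo-4-phenylbuta-1,3-diene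
Product: 17 methyl (1R,3R,3aS,4S,5R,7aS)-4,5-diethyl-1,3,7-trimethyl-2-oxo-5-[(E)-2-phenylethenyl]-2,3,3a,4,5,7a-hexahydro-1H-indene-4-carboxylate, via tetraenyl ketone 16 (not isolated)
Conditions: Pd2(dba)3 (5 mol %), AsPh3 (20 mol %), CuI (copper monoiodide, 20 mol %), DMF, 35 °C; then PhMe, BHT, 80 °C
Reagents that add atoms: none
Why: Stille cross-coupling (oxidative addition of zerovalent palladium into the C–I bond of 15, copper-assisted transmetalation from tin, retention at both alkenes) assembles the (7E,9E,11E)-triene of 16, which on warming closes by an intramolecular Diels–Alder reaction (C3–C7 and C2–C10) through the endo transition state with the ester under the diene that gives the trans ring fusion; the diene face is fixed by C6 and the dienophile face by C4, because allylic 1,3-strain (C6–H toward the C8 methyl, C4–H toward the C2 ethyl) leaves one reactive conformer, so C2, C3, C7 and C10 are set in one event.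

**Step 11**
Reactants: 17 methyl (1R,3R,3aS,4S,5R,7aS)-4,5-diethyl-1,3,7-trimethyl-2-oxo-5-[(E)-2-phenylethenyl]-2,3,3a,4,5,7a-hexahydro-1H-indene-4-carboxylate
Product: 18 dinorspiculoic acid A, (1R,3R,3aS,4S,5R,7aS)-4,5-diethyl-1,3,7-trimethyl-2-oxo-5-[(E)-2-phenylethenyl]-2,3,3a,4,5,7a-hexahydro-1H-indene-4-carboxylic acid
Conditions: NaSEt (5 equiv), DMF, 80 °C; then 1 M HCl
Reagents that add atoms: none
Why: SN2 dealkylation by thiolate at the O-methyl carbon avoids the carbonyl flanked by two quaternary carbons where hydroxide would not attack, and the basic medium can only move the two ketone α-centres toward the all-trans arrangement they already have.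

**Compound list**
1 | rac-2-methylbut-3-en-1-ol | C=CC(C)CO | starting material
2 | methyl 2-ethylacrylate (methyl 2-methylidenebutanoate) | CCC(=C)C(=O)OC | starting material
3 | methyl (2E)-2-ethyl-5-hydroxy-4-methylpent-2-enoate, racemic | CC/C(=C\C(C)CO)C(=O)OC | intermediate
4 | methyl (2E)-2-ethyl-4-methyl-5-oxopent-2-enoate, racemic | CC/C(=C\C(C)C=O)C(=O)OC | intermediate
5 | pent-3-yn-2-one | CC#CC(C)=O | starting material
6 | (S)-pent-3-yn-2-ol | C[C@H](O)C#CC | intermediate
7 | (S)-pent-3-yn-2-yl methanesulfonate | C[C@H](OS(C)(=O)=O)C#CC | intermediate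
8 | (M)-ethyl(penta-2,3-dien-2-yl)zinc (allenylzinc) | CC[Zn]C(C)=[C@]=C([H])C | intermediate
9 | methyl (2E,4R,5S,6R)-2-ethyl-5-hydroxy-4,6-dimethylnon-2-en-7-ynoate | CC/C(=C\[C@@H](C)[C@H](O)[C@H](C)C#CC)C(=O)OC | intermediate
10 | methyl (2E,4R,5S,6R,7E)-2-ethyl-5-hydroxy-4,6-dimethyl-8-(tributylstannyl)nona-2,7-dienoate | CC/C(=C\[C@@H](C)[C@H](O)[C@H](C)/C=C(\C)[Sn](CCCC)(CCCC)CCCC)C(=O)OC | intermediate
11 | methyl (2E,4R,6R,7E)-2-ethyl-4,6-dimethyl-5-oxo-8-(tributylstannyl)nona-2,7-dienoate | CC/C(=C\[C@@H](C)C(=O)[C@H](C)/C=C(\C)[Sn](CCCC)(CCCC)CCCC)C(=O)OC | intermediate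
12 | (E)-(2-bromoethenyl)benzene | Br/C=C/c1ccccc1 | starting material
13 | (E)-but-1-en-3-yn-1-ylbenzene | C#C/C=C/c1ccccc1 | intermediate
14 | [(1E,3E)-2-ethyl-4-phenylbuta-1,3-dien-1-yl]copper (MgBr2 complex) | CC/C(=C\[Cu])/C=C/c1ccccc1 | intermediate
15 | (1E,3E)-2-ethyl-1-iodo-4-phenylbuta-1,3-diene | CC/C(=C\I)/C=C/c1ccccc1 | intermediate
16 | methyl (2E,4R,6R,7E,9E,11E)-2,10-diethyl-4,6,8-trimethyl-5-oxo-12-phenyldodeca-2,7,9,11-tetraenoate | CC/C(=C\[C@@H](C)C(=O)[C@H](C)/C=C(\C)/C=C(CC)/C=C/c1ccccc1)C(=O)OC | intermediate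
17 | methyl (1R,3R,3aS,4S,5R,7aS)-4,5-diethyl-1,3,7-trimethyl-2-oxo-5-[(E)-2-phenylethenyl]-2,3,3a,4,5,7a-hexahydro-1H-indene-4-carboxylate | CC[C@@]1(/C=C/c2ccccc2)C=C(C)[C@H]2[C@@H]([C@@H](C)C(=O)[C@@H]2C)[C@]1(CC)C(=O)OC | intermediate
18 | dinorspiculoic acid A | CC[C@@]1(/C=C/c2ccccc2)C=C(C)[C@H]2[C@@H]([C@@H](C)C(=O)[C@@H]2C)[C@]1(CC)C(=O)O | target

**Totals**
Total steps: 11. Longest linear sequence: 7 (steps 1, 2, 5, 6, 7, 10, 11).

**Three steps most likely to fail, with fallbacks**

Step 10 (coupling-triggered bicyclisation). The keto stannane 11 may couple sluggishly, or C4/C6 may erode while the ketone sits with the catalyst in DMF. The fallback sets out from 10 (and 15) and comes back at 17. The same Stille coupling is run at the alcohol oxidation level and gives methyl (2E,4R,5R,6R,7E,9E,11E)-2,10-diethyl-5-hydroxy-4,6,8-trimethyl-12-phenyldodeca-2,7,9,11-tetraenoate F1, which has no enolisable ketone and can be purified. Dess–Martin oxidation in CH2Cl2 then gives 16 free of metals and polar solvent, and warming in toluene at 80 °C closes it to 17. This way also bypasses step 7.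

Step 5 (propargylation of a labile aldehyde). Aldehyde 4 may isomerise to the conjugated enal before it is trapped, or the C4 selection may be poor. The fallback sets out from 7 and comes back at 9. Aldehyde 4 is replaced by the configurationally robust, Felkin-matched Roche-ester aldehyde (R)-3-[(tert-butyldimethylsilyl)oxy]-2-methylpropanal F2. The same palladium/Et2Zn propargylation gives (2R,3R,4R)-1-[(tert-butyldimethylsilyl)oxy]-2,4-dimethylhept-5-yn-3-ol F3 as one isomer, and TBAF gives (2R,3R,4R)-2,4-dimethylhept-5-yne-1,3-diol F4. TEMPO/PhI(OAc)2 oxidises only the primary alcohol to (2S,3R,4R)-3-hydroxy-2,4-dimethylhept-5-ynal F5. Wittig olefination of crude F5 with methyl 2-(triphenylphosphoranylidene)butanoate installs the E enoate and gives 9 as the pure 4R isomer. Steps 1 and 2 then fall away.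

Step 1 (cross-metathesis to a trisubstituted enoate with an α-branched alkene). Conversion may be low. The fallback sets out from 1 and comes back at 3. Ozonolysis (O3, CH2Cl2/MeOH, −78 °C; Me2S) gives 3-hydroxy-2-methylpropanal F6, used crude. Wittig olefination with methyl 2-(triphenylphosphoranylidene)butanoate (PhMe, 60 °C) gives 3 as the E isomer.

**Further compounds**
F1 | step 10 | methyl (2E,4R,5R,6R,7E,9E,11E)-2,10-diethyl-5-hydroxy-4,6,8-trimethyl-12-phenyldodeca-2,7,9,11-tetraenoate | CC/C(=C\[C@@H](C)[C@H](O)[C@H](C)/C=C(\C)/C=C(CC)/C=C/c1ccccc1)C(=O)OC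
F2 | step 5 | (R)-3-[(tert-butyldimethylsilyl)oxy]-2-methylpropanal | C[C@H](CO[Si](C)(C)C(C)(C)C)C=O
F3 | step 5 | (2R,3R,4R)-1-[(tert-butyldimethylsilyl)oxy]-2,4-dimethylhept-5-yn-3-ol | C[C@H](CO[Si](C)(C)C(C)(C)C)[C@H](O)[C@H](C)C#CC
F4 | step 5 | (2R,3R,4R)-2,4-dimethylhept-5-yne-1,3-diol | C[C@H](CO)[C@H](O)[C@H](C)C#CC
F5 | step 5 | (2S,3R,4R)-3-hydroxy-2,4-dimethylhept-5-ynal | C[C@H](C=O)[C@H](O)[C@H](C)C#CC
F6 | step 1 | 3-hydroxy-2-methylpropanal (racemic) | CC(CO)C=O
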